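The numbers in the tables are calculated with made-up constants; noise was put on by code.

Count in monomer units per chain begun: that is the measure you are asked for on green and teal.

in all of them: free monomer 0.42 M; initiator 2.9 mol%

| charge | transfer agent | remark | time |
|---|---|---|---|
| midnight | 0.018 M | run made earlier |  |
| winter | 0.033 M | run made earlier |  |
| green | 0.0126 M |  | 40 min |
| teal | 0.0250 M |  | 40 min |

| run | time / min | monomer in chains / % | free monomer / % |
|---|---|---|---|
| midnight | 2.00 | 69.8 | 30.2 |
| midnight | 5.00 | 89.6 | 9.7 |
| midnight | 10.0 | 95.7 | 4.0 |
| midnight | 15.0 | 98.0 | 3.2 |
| midnight | 20.0 | 99.6 | 0.9 |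
| midnight | 30.0 | 98.7 | 0.4 |
| winter | 5.00 | 90.5 | 10.9 |
| winter | 10.0 | 96.5 | 4.0 |
| winter | 15.0 | 97.9 | 2.0 |
| winter | 20.0 | 97.9 | 2.1 |
| winter | 25.0 | 97.8 | 1.4 |
| winter | 30.0 | 99.2 | 0.4 |

(scatter of a reading: 0.5 percentage points)

- the average divides the monomer in chains by the number of chains begun, living and dead together
- the earlier runs do not show the number of chains; that part of a forecast is a guess

- which of the two ends with the longer chains by the average number of monomer units in a chain (chains begun, living or dead) ("neither" if they lie within 10%) (green / teal / neither)
- average number of monomer units in a chain (chains begun, living or dead) at the end, green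
- average number of monomer units in a chain (chains begun, living or dead) at the end, teal

Here is what looks wrong. The winter run carries 1.83 times the transfer agent of the midnight run, 7.86% of the free monomer charged against 4.29%. Yet at 10.0 min free monomer reads 4.0% in midnight and 4.0% in winter, with a scatter of 0.5 percentage points.

You clear this up by asking what the end state must be. Midnight and winter agree at that reading, so as my own assumption I let the initiator begin the chains and count none as begun by the transfer agent. Then the quantity to carry is the ration, 34.5, the monomer units charged per initiator. Green and teal hold the same 2.9 mol% of initiator, so I expect about 34.5 in each and neither longer; these runs don't show the chain count, so this is a guess.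

The forecast differs from my reckoning. It holds that “Chains begun equal the transfer agent plus initiator-derived chains”, and it gives 22 for green and 13.5 for teal, with green longer.

The flasks end at 40.9 in green and 40.3 in teal, so the answer is neither.

    free monomer + initiator → living end + monomer in chains (k = 0.0300 M⁻¹ s⁻¹)
    free monomer + living end → monomer in chains + living end, rate k2*[living end]*[free monomer] (k = 3.50 M⁻¹ s⁻¹)
    living end + transfer agent → dead chain (kL = 0.0380 M⁻¹ s⁻¹)
    2 living end → dead end (k = 2.30 M⁻¹ s⁻¹)

In green at 1.20 min, free monomer goes into growth 63 times as fast as into chain starts, and at 40.0 min still 9.6 times. By then 0.484% of the free monomer, the limiting reagent, is left, beside 16.2% of the initiator, so the ration times 99.5% in chains, over 83.8% of the initiator used, makes 40.9. The neighbour of green at 1.7 mol% of initiator has a ration of 58.8, uses 93.2% of its initiator, reckons to 62.3, and ends at 62.3.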